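Readings and results are calculated with made-up constants; the scatter is artificial.

4.8% of complex with two exchanged stood in epsilon at 8.00 min, down from 15.4% at 3.00 min, and my choice for ochre hung on that fall: read it at 10 min as a finished flask, or add a later reading.

| flask | starting complex | incoming ligand | capture agent | remark | time |
|---|---|---|---|---|---|
| theta | 1 mM | 0.70 mM | 0.020 mM | run made earlier |  |
| epsilon | 1 mM | 3.1 mM | 0.020 mM | run made earlier |  |
| green | 1.0 mM | 0.500 mM | 0.0200 mM |  | 10 min |
| ochre | 1.0 mM | 2.50 mM | 0.0200 mM |  | 10 min |

| run | time / min | complex with three exchanged / % | complex with two exchanged / % |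
|---|---|---|---|
| theta | 1.33 | 0.5 | 2.9 |
| theta | 3.00 | 0 | 3.6 |
| theta | 4.00 | 0.1 | 3.2 |
| theta | 6.00 | 0.3 | 3.3 |
| theta | 8.00 | 1.2 | 4.2 |
| theta | 10.0 | 0.7 | 2.6 |
| epsilon | 0.500 | 1.6 | 20.1 |
| epsilon | 1.50 | 8.7 | 21.6 |
| epsilon | 3.00 | 15.3 | 15.4 |
| epsilon | 4.00 | 17.7 | 12.1 |
| epsilon | 6.00 | 23.6 | 8.2 |
| epsilon | 8.00 | 26.5 | 4.8 |
| epsilon | 10.0 | 28.5 | 3.6 |

(readings scatter by 0.5 percentage points)

- which of these holds the largest part of the starting complex at the end of green (starting complex / complex with two exchanged / complex with one exchanged / complex with three exchanged)
- which of these holds the largest part of the starting complex at the end of ochre (starting complex / complex with two exchanged / complex with one exchanged / complex with three exchanged)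
- complex with three exchanged at the end of ochre, in percent of the starting complex charged



Between those readings the sum of complexes with two and three exchanged stayed flat in epsilon, 30.7% and then 31.3%, so I took the one to be turning into the other, with a pseudo-first-order constant read as 0.233 min⁻¹. Theta, charged with 0.70 mM of ligand against 1 mM of complex, still held 2.6% of complex with two exchanged at 10.0 min, so I took the step to need free ligand. If each starting complex took one ligand, each complex with two exchanged one more and each with three exchanged two more, epsilon had [incoming ligand] of 1.55 mM at 6.00 min. Half-life times [incoming ligand] then comes to 4.60 mM·min, and this I carried as the half-life product: on this reading, the half-life of complex with two exchanged is the product divided by [incoming ligand].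

Ochre keeps at most 1.50 mM of ligand once its starting complex has taken one each, so that half-life is at shortest 3.06 min. Even counted from the start, 10 min is 3.27 half-lives, which leaves 10.4% of the complex with two exchanged unconverted. I would therefore charge ochre as written and add a later reading. Green, charged with 0.500 mM against 1.0 mM, should lose its ligand as I took theta to have done, so I would add no later reading there.

The forecast named starting complex for green and complex with one exchanged for ochre, with 19% (16% to 22%) of complex with three exchanged, holding that “The one-exchanged complex looks essentially dead-ended”. My product gives no such figure, only the later reading.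

The answer for green was starting complex, at 52.0%. The answer for ochre was complex with three exchanged, at 20.5%, and that flask held 0% of complex with one exchanged and 73.3% of side product.

    complex with one exchanged → side product (k = 0.0811 s⁻¹)
    complex with two exchanged + incoming ligand → leaving ligand + complex with three exchanged (k = 2.57 M⁻¹ s⁻¹)
    complex with one exchanged + incoming ligand → leaving ligand + complex with two exchanged (k = 16.4 M⁻¹ s⁻¹)
    starting complex + incoming ligand → leaving ligand + complex with one exchanged (k = 19.7 M⁻¹ s⁻¹)
    complex with one exchanged + capture agent → trapped intermediate (k = 134 M⁻¹ s⁻¹)

Ochre had not come to rest. Its end [incoming ligand] of 1.04 mM makes the half-life product give 4.42 min for its 4.82% of complex with two exchanged, against 4.3 min from the constants. Green's end [incoming ligand] of 5.05 × 10⁻⁴ mM gives 9090 min, and its complex with two exchanged stood at 1.78% and still at 1.78% after 100 min. At ten times the time, ochre's complex with two exchanged fell to 0% and its complex with three exchanged rose to 25.3%.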